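**Assumption:** positions are given in labdane numbering (ring A C1–C5/C10, ring B C5–C10, side chain C11–C16, C17 on C8, C18 = CH2O and C19 = CH3 on C4, C20 = CH3 on C10). Target relative configuration: C19 and C11 cis to C20; C18, H5, H9 and 6-OH trans to C20.

## Retrosynthetic overview
1. 19 ⇐ 18 (desilylation) ⇐ diene ester 16: hydroboration–oxidation of the ring B 5,7-diene sets C5–H and C6–OH.
2. 16 ⇐ triene 13 + methyl but-2-ynoate 14 (C12–C13 bond, E-alkene by syn carbocupration); 13 ⇐ vinyl ketone 11 (dienyl triflate, methyl coupling).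
3. Key step: 11 ⇐ allyl carbinol 10 by ring expansion; a 1,2-shift of the quaternary C10 from C8 to C9 turns the cyclopentanol into six-membered ring B.
4. 10 ⇐ enedione 4 + allylmagnesium bromide 5 + a C1 electrophile (C4 quaternary centre by deconjugative alkylation, C3 deoxygenated); 4 ⇐ 1 + 2 (asymmetric Robinson annulation).
5. Ring order: cyclopentane (from 1) → ring A (annulation) → ring B (expansion of the five-membered ring).

## Route

**Step 1**
Reactants: 1 2-methylcyclopentane-1,3-dione; 2 pent-1-en-3-one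
Product: 4 (7aR)-4,7a-dimethyl-2,3,7,7a-tetrahydro-1H-indene-1,5(6H)-dione, via triketone 3 (not isolated)
Conditions: H2O, AcOH (cat.), 70 °C; concentrate; D-phenylalanine (1 equiv), camphorsulfonic acid (0.5 equiv), DMF, 30 → 70 °C; recrystallise
Reagents that add atoms: none
Why: Michael addition followed by amino-acid-mediated enamine aldol condensation (Hajos–Parrish-type Robinson annulation); the D-amino acid selects one of the two enantiotopic ring carbonyls and so sets the quaternary methyl centre (future C10) as R.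

**Step 2**
Reactants: 4 (7aR)-4,7a-dimethyl-2,3,7,7a-tetrahydro-1H-indene-1,5(6H)-dione; 5 allylmagnesium bromide
Product: 8 (1R,4S,7aR)-1-hydroxy-4,7a-dimethyl-1-(prop-2-en-1-yl)-4-{[tri(propan-2-yl)silyl]oxymethyl}-1,2,4,6,7,7a-hexahydro-5H-inden-5-one, via potassium dienolate 6 (not isolated), via magnesium alkoxide dienolate 7 (not isolated)
Conditions: KH (1.05 equiv), THF, 0 °C → rt; CH2=CHCH2MgBr (1.2 equiv), −78 °C; then i-Pr3SiOCH2Cl (1.4 equiv), −78 → 0 °C; aq NH4Cl
Reagents that add atoms: (triisopropylsiloxy)methyl chloride (TOM-Cl), ClCO[Si](C(C)C)(C(C)C)C(C)C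
Why: Irreversible deprotonation gives the extended dienolate, which masks the enone while the Grignard reagent adds to the only free carbonyl (C8, anti to the angular methyl); the same dienolate is then C-alkylated at C4 anti to the angular methyl, which sets the C4 quaternary centre (CH2O trans to C20) and moves the alkene to C5=C6 (in situ enolate protection, 1,2-addition, deconjugative alpha-alkylation).

**Step 3**
Reactants: 8 (1R,4S,7aR)-1-hydroxy-4,7a-dimethyl-1-(prop-2-en-1-yl)-4-{[tri(propan-2-yl)silyl]oxymethyl}-1,2,4,6,7,7a-hexahydro-5H-inden-5-one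
Product: 10 (1R,4S,7aR)-4,7a-dimethyl-1-(prop-2-en-1-yl)-4-{[tri(propan-2-yl)silyl]oxymethyl}-2,4,5,6,7,7a-hexahydro-1H-inden-1-ol, via tosylhydrazone 9 (not isolated)
Conditions: TsNHNH2 (1.3 equiv), pyridinium tosylate (cat.), EtOH, 70 °C; concentrate; catecholborane (3 equiv), CHCl3, 0 °C → rt; NaOAc·3H2O, 60 °C
Reagents that add atoms: none
Why: C3 is now the only ketone, so tosylhydrazone formation and hydride reduction with loss of sulfinate and N2 (Kabalka-type reductive deoxygenation, a mild Wolff–Kishner equivalent) give the CH2 group without touching the tertiary alcohol, silyl ether or alkenes; no stereocentre is involved.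

**Step 4**
Reactants: 10 (1R,4S,7aR)-4,7a-dimethyl-1-(prop-2-en-1-yl)-4-{[tri(propan-2-yl)silyl]oxymethyl}-2,4,5,6,7,7a-hexahydro-1H-inden-1-ol
Product: 11 (1S,5S,8aS)-1-ethenyl-5,8a-dimethyl-5-{[tri(propan-2-yl)silyl]oxymethyl}-1,5,6,7,8,8a-hexahydronaphthalen-2(3H)-one
Conditions: Pd(OAc)2 (10 mol %), 1,2-bis(phenylsulfinyl)ethane (10 mol %), 1,4-benzoquinone (2 equiv), (PhO)2P(O)OH (20 mol %), 1,4-dioxane, 45 °C
Reagents that add atoms: none
Why: Proposed new method: divalent palladium/bis-sulfoxide cleaves the allylic C9–H of the terminal olefin to a pi-allyl, whose internal carbon (C9) is attacked by the electron-rich C8–C10 sigma bond anti to palladium while the hydroxyl becomes the C8 carbonyl (semipinacol 1,2-shift, five- to six-membered ring), and the zerovalent palladium released is reoxidised by the quinone; the quaternary C10 is expected to migrate in preference to the C7 methylene and does so with retention, and the rotamer that keeps the allyl chain next to the small oxygen rather than the ring CH2 puts the vinyl group cis to C20; the closest known reactions are palladium/sulfoxide allylic C–H oxidation of terminal olefins and the pi-allylpalladium Wagner–Meerwein ring expansion of cyclobutanol-derived allylic carbonates, which have not been combined and not shown on an unstrained cyclopentanol.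

**Step 5**
Reactants: 11 (1S,5S,8aS)-1-ethenyl-5,8a-dimethyl-5-{[tri(propan-2-yl)silyl]oxymethyl}-1,5,6,7,8,8a-hexahydronaphthalen-2(3H)-one
Product: 12 (1S,5S,8aS)-1-ethenyl-5,8a-dimethyl-5-{[tri(propan-2-yl)silyl]oxymethyl}-1,5,6,7,8,8a-hexahydronaphthalen-2-yl trifluoromethanesulfonate
Conditions: KN(SiMe3)2 (1.2 equiv), THF, −78 °C (ketone added to base); PhNTf2 (1.3 equiv), −78 → 0 °C
Reagents that add atoms: N-phenylbis(trifluoromethanesulfonimide), O=S(=O)(N(c1ccccc1)S(=O)(=O)C(F)(F)F)C(F)(F)F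
Why: Kinetic deprotonation takes the unhindered, doubly activated C7 methylene rather than the hindered tertiary C9–H next to the quaternary carbon, and O-triflation of the extended enolate gives the 5,7-dien-8-yl triflate (enol triflate formation); inverse addition avoids proton exchange, so C9 is fixed from here on.

**Step 6**
Reactants: 12 (1S,5S,8aS)-1-ethenyl-5,8a-dimethyl-5-{[tri(propan-2-yl)silyl]oxymethyl}-1,5,6,7,8,8a-hexahydronaphthalen-2-yl trifluoromethanesulfonate
Product: 13 (1R,5S,8aS)-1-ethenyl-2,5,8a-trimethyl-5-{[tri(propan-2-yl)silyl]oxymethyl}-1,5,6,7,8,8a-hexahydronaphthalene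
Conditions: MeZnCl (2 equiv), Pd(PPh3)4 (5 mol %), THF, 50 °C
Reagents that add atoms: methylzinc chloride, C[Zn]Cl
Why: Negishi coupling of the alkenyl triflate installs C17 with the ring B diene geometry fixed by the ring; no stereocentre changes.

**Step 7**
Reactants: 13 (1R,5S,8aS)-1-ethenyl-2,5,8a-trimethyl-5-{[tri(propan-2-yl)silyl]oxymethyl}-1,5,6,7,8,8a-hexahydronaphthalene; 14 methyl but-2-ynoate
Product: 16 methyl (2E)-3-methyl-5-[(1R,5S,8aS)-2,5,8a-trimethyl-5-{[tri(propan-2-yl)silyl]oxymethyl}-1,5,6,7,8,8a-hexahydronaphthalen-1-yl]pent-2-enoate, via B-alkyl-9-BBN adduct 15 (not isolated)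
Conditions: 9-BBN-H dimer (0.55 equiv), THF, 0 °C → rt; then 14 (1.5 equiv), CuOAc (5 mol %), P(OPh)3 (10 mol %), KOt-Bu (10 mol %), t-BuOH (1.5 equiv), 1,4-dioxane, 40 °C
Reagents that add atoms: none
Why: 9-BBN hydroborates only the monosubstituted vinyl group (anti-Markovnikov), and copper-catalysed conjugate addition of the B-alkyl group to the alkynoate by syn carbocupration and protonation places the chain cis to H, which gives the E enoate and the C12–C13 bond.

**Step 8**
Reactants: 16 methyl (2E)-3-methyl-5-[(1R,5S,8aS)-2,5,8a-trimethyl-5-{[tri(propan-2-yl)silyl]oxymethyl}-1,5,6,7,8,8a-hexahydronaphthalen-1-yl]pent-2-enoate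
Product: 18 methyl (2E)-5-[(1R,4R,4aS,5S,8aS)-4-hydroxy-2,5,8a-trimethyl-5-{[tri(propan-2-yl)silyl]oxymethyl}-1,4,4a,5,6,7,8,8a-octahydronaphthalen-1-yl]-3-methylpent-2-enoate, via C6 alkylborane 17 (not isolated)
Conditions: BH3·THF (1.5 equiv), THF, 0 °C; then 3 M NaOH, 30% H2O2, 0 °C
Reagents that add atoms: hydrogen peroxide, OO
Why: Syn addition of H–B across C5=C6 of the homoannular diene from the face opposite the C19 and C20 methyl groups puts boron on C6 and hydrogen on C5 (trans ring fusion), and oxidation with retention gives the equatorial 6-OH with the C7=C8 alkene left in place (hydroboration–oxidation, as with steroidal 5,7-dienes); the electron-poor enoate reacts more slowly.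

**Step 9**
Reactants: 18 methyl (2E)-5-[(1R,4R,4aS,5S,8aS)-4-hydroxy-2,5,8a-trimethyl-5-{[tri(propan-2-yl)silyl]oxymethyl}-1,4,4a,5,6,7,8,8a-octahydronaphthalen-1-yl]-3-methylpent-2-enoate
Product: 19 methyl (2E)-5-[(1R,4R,4aS,5S,8aS)-4-hydroxy-5-(hydroxymethyl)-2,5,8a-trimethyl-1,4,4a,5,6,7,8,8a-octahydronaphthalen-1-yl]-3-methylpent-2-enoate (CNP0149445.1)
Conditions: Bu4NF (2 equiv), THF, rt → 40 °C
Reagents that add atoms: none
Why: Fluoride cleaves the silyl ether (desilylation) without affecting the ester, the allylic alcohol or any stereocentre.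

## Compound list
1 | 2-methylcyclopentane-1,3-dione | CC1C(=O)CCC1=O | starting material
2 | pent-1-en-3-one (ethyl vinyl ketone) | CCC(=O)C=C | starting material
3 | 2-methyl-2-(3-oxopentyl)cyclopentane-1,3-dione | CCC(=O)CCC1(C)C(=O)CCC1=O | intermediate (not isolated)
4 | (7aR)-4,7a-dimethyl-2,3,7,7a-tetrahydro-1H-indene-1,5(6H)-dione | O=C1CCC2=C(C)C(=O)CC[C@@]12C | intermediate
5 | allylmagnesium bromide | C=CC[Mg]Br | starting material
6 | potassium extended dienolate of 4 (O–C3=C4–C5=C6, C8 ketone free) | O=C1CC=C2C(C)=C([O-])CC[C@@]12C.[K+] | intermediate (not isolated)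
7 | C8 allyl adduct of 6 (bromomagnesium tertiary alkoxide, potassium dienolate; allyl anti to the angular methyl) | C=CC[C@@]1([O-])CC=C2C(C)=C([O-])CC[C@@]12C.[K+].[Mg+2].[Br-] | intermediate (not isolated)
8 | (1R,4S,7aR)-1-hydroxy-4,7a-dimethyl-1-(prop-2-en-1-yl)-4-{[tri(propan-2-yl)silyl]oxymethyl}-1,2,4,6,7,7a-hexahydro-5H-inden-5-one | C=CC[C@@]1(O)CC=C2[C@@](C)(CO[Si](C(C)C)(C(C)C)C(C)C)C(=O)CC[C@@]12C | intermediate
9 | 4-methylbenzenesulfonylhydrazone of 8 at the ring ketone | C=CC[C@@]1(O)CC=C2[C@@](C)(CO[Si](C(C)C)(C(C)C)C(C)C)C(=NNS(=O)(=O)c3ccc(C)cc3)CC[C@@]12C | intermediate (not isolated)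
10 | (1R,4S,7aR)-4,7a-dimethyl-1-(prop-2-en-1-yl)-4-{[tri(propan-2-yl)silyl]oxymethyl}-2,4,5,6,7,7a-hexahydro-1H-inden-1-ol | C=CC[C@@]1(O)CC=C2[C@@](C)(CO[Si](C(C)C)(C(C)C)C(C)C)CCC[C@@]12C | intermediate
11 | (1S,5S,8aS)-1-ethenyl-5,8a-dimethyl-5-{[tri(propan-2-yl)silyl]oxymethyl}-1,5,6,7,8,8a-hexahydronaphthalen-2(3H)-one (vinyl cis to the angular methyl) | C=C[C@@H]1C(=O)CC=C2[C@@](C)(CO[Si](C(C)C)(C(C)C)C(C)C)CCC[C@@]12C | intermediate
12 | (1S,5S,8aS)-1-ethenyl-5,8a-dimethyl-5-{[tri(propan-2-yl)silyl]oxymethyl}-1,5,6,7,8,8a-hexahydronaphthalen-2-yl trifluoromethanesulfonate | C=C[C@@H]1C(OS(=O)(=O)C(F)(F)F)=CC=C2[C@@](C)(CO[Si](C(C)C)(C(C)C)C(C)C)CCC[C@@]12C | intermediate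
13 | (1R,5S,8aS)-1-ethenyl-2,5,8a-trimethyl-5-{[tri(propan-2-yl)silyl]oxymethyl}-1,5,6,7,8,8a-hexahydronaphthalene | C=C[C@@H]1C(C)=CC=C2[C@@](C)(CO[Si](C(C)C)(C(C)C)C(C)C)CCC[C@@]12C | intermediate
14 | methyl but-2-ynoate | CC#CC(=O)OC | starting material
15 | 9-{2-[(1R,5S,8aS)-2,5,8a-trimethyl-5-{[tri(propan-2-yl)silyl]oxymethyl}-1,5,6,7,8,8a-hexahydronaphthalen-1-yl]ethyl}-9-borabicyclo[3.3.1]nonane | C1CCC2CCCC1B2CC[C@@H]3C(C)=CC=C4[C@@](C)(CO[Si](C(C)C)(C(C)C)C(C)C)CCC[C@@]34C | intermediate (not isolated)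
16 | methyl (2E)-3-methyl-5-[(1R,5S,8aS)-2,5,8a-trimethyl-5-{[tri(propan-2-yl)silyl]oxymethyl}-1,5,6,7,8,8a-hexahydronaphthalen-1-yl]pent-2-enoate | COC(=O)/C=C(\C)CC[C@@H]1C(C)=CC=C2[C@@](C)(CO[Si](C(C)C)(C(C)C)C(C)C)CCC[C@@]12C | intermediate
17 | alkylborane of 16: BH2 on C6 and H on C5, both trans to the C10 methyl | COC(=O)/C=C(\C)CC[C@@H]1C(C)=C[C@@H](B)[C@@H]2[C@@](C)(CO[Si](C(C)C)(C(C)C)C(C)C)CCC[C@@]12C | intermediate (not isolated)
18 | methyl (2E)-5-[(1R,4R,4aS,5S,8aS)-4-hydroxy-2,5,8a-trimethyl-5-{[tri(propan-2-yl)silyl]oxymethyl}-1,4,4a,5,6,7,8,8a-octahydronaphthalen-1-yl]-3-methylpent-2-enoate | COC(=O)/C=C(\C)CC[C@@H]1C(C)=C[C@@H](O)[C@@H]2[C@@](C)(CO[Si](C(C)C)(C(C)C)C(C)C)CCC[C@@]12C | intermediate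
19 | methyl (2E)-5-[(1R,4R,4aS,5S,8aS)-4-hydroxy-5-(hydroxymethyl)-2,5,8a-trimethyl-1,4,4a,5,6,7,8,8a-octahydronaphthalen-1-yl]-3-methylpent-2-enoate | COC(=O)/C=C(\C)CC[C@@H]1C(C)=C[C@@H](O)[C@@H]2[C@@](C)(CO)CCC[C@@]12C | target

## Step count and risks
Total: 9 steps. Longest linear sequence: 9 steps (1/2 → 19; 5 and 14 enter as purchased reagents).

**Step 4 (the proposed new ring expansion).** Risks: slow C–H cleavage next to the fully substituted carbinol, retro-allylation, migration of the C7 methylene instead of C10, and the C9 epimer ratio, which is kinetic because base equilibration is not expected to give a useful bias. Fallback with known chemistry, setting out from 10 and coming back at 11: SeO2 (cat.)/t-BuOOH hydroxylates the allylic CH2 of the terminal allyl group to give the vinyl-substituted 1,2-diol F1 (the ring alkene has no allylic hydrogen on its substituted end). MsCl/Et3N at −20 °C mesylates only the secondary allylic hydroxyl to give the mesylate F2. AlEt3 in CH2Cl2 at −78 °C then triggers the pinacol-type 1,2-shift of the quaternary ring carbon with loss of mesylate, giving 11.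

**Step 2 (one-pot masking, allylation, alkylation).** Risks: incomplete or wrong-site enolisation, O- instead of C-alkylation by the chloromethyl ether, and alkylation of the tertiary alkoxide. Fallback, setting out from 4 and coming back at 10, protects C8 by a redox detour. NaBH4 (EtOH, −20 °C) reduces only the saturated ketone to the hydroxy enone F3. KOt-Bu/TOM-Cl alkylates C4 to give the hydroxy ketone F4. TsNHNH2 gives the tosylhydrazone F5, and catecholborane/NaOAc·3H2O gives the deoxygenated alcohol F6. Dess–Martin periodinane gives the ketone F7, and allylmagnesium bromide 5 (CeCl3, THF, −78 °C) gives 10.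

**Step 8 (diene hydroboration).** Risks: attack at C7 instead of C6, 1,3-boron shift of the allylic borane, and competing reduction of the enoate. Fallback, setting out from 11 and coming back at 18, goes through a C6 ketone.
- 9-BBN gives the borane F8, and CuOAc-catalysed addition to 14 gives the keto ester F9.
- RhCl3·3H2O (cat., EtOH) moves C5=C6 into conjugation to give the enone F10 (H5 trans to C20).
- MeLi/CeCl3 gives the tertiary allylic alcohol F11.
- Pyridinium chlorochromate, [C5H5NH][CrO3Cl], effects oxidative 1,3-transposition to the 8-methyl-7-en-6-one F12.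
- NaBH4/CeCl3 delivers hydride from the open face to give the axial 6-epi alcohol F13.
- Mitsunobu inversion (4-nitrobenzoic acid, PPh3, DIAD) gives the equatorial ester F14, and K2CO3/MeOH gives 18.

## Further compounds
F1 | step 4 | 1-[(1R,4S,7aR)-1-hydroxy-4,7a-dimethyl-4-{[tri(propan-2-yl)silyl]oxymethyl}-2,4,5,6,7,7a-hexahydro-1H-inden-1-yl]prop-2-en-1-ol (both carbinol epimers) | C=CC(O)[C@@]1(O)CC=C2[C@@](C)(CO[Si](C(C)C)(C(C)C)C(C)C)CCC[C@@]12C
F2 | step 4 | secondary allylic methanesulfonate of F1 | C=CC(OS(C)(=O)=O)[C@@]1(O)CC=C2[C@@](C)(CO[Si](C(C)C)(C(C)C)C(C)C)CCC[C@@]12C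
F3 | step 2 | (1R,7aR)-1-hydroxy-4,7a-dimethyl-1,2,3,6,7,7a-hexahydro-5H-inden-5-one | O[C@@H]1CCC2=C(C)C(=O)CC[C@@]12C
F4 | step 2 | (1R,4S,7aR)-1-hydroxy-4,7a-dimethyl-4-{[tri(propan-2-yl)silyl]oxymethyl}-1,2,4,6,7,7a-hexahydro-5H-inden-5-one | O[C@@H]1CC=C2[C@@](C)(CO[Si](C(C)C)(C(C)C)C(C)C)C(=O)CC[C@@]12C
F5 | step 2 | 4-methylbenzenesulfonylhydrazone of F4 | O[C@@H]1CC=C2[C@@](C)(CO[Si](C(C)C)(C(C)C)C(C)C)C(=NNS(=O)(=O)c3ccc(C)cc3)CC[C@@]12C
F6 | step 2 | (1R,4S,7aR)-4,7a-dimethyl-4-{[tri(propan-2-yl)silyl]oxymethyl}-2,4,5,6,7,7a-hexahydro-1H-inden-1-ol | O[C@@H]1CC=C2[C@@](C)(CO[Si](C(C)C)(C(C)C)C(C)C)CCC[C@@]12C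
F7 | step 2 | (4S,7aR)-4,7a-dimethyl-4-{[tri(propan-2-yl)silyl]oxymethyl}-2,4,5,6,7,7a-hexahydro-1H-inden-1-one | O=C1CC=C2[C@@](C)(CO[Si](C(C)C)(C(C)C)C(C)C)CCC[C@@]12C
F8 | step 8 | B-alkyl-9-BBN adduct of 11 (boron on the terminal carbon of the former vinyl group) | C1CCC2CCCC1B2CC[C@@H]3C(=O)CC=C4[C@@](C)(CO[Si](C(C)C)(C(C)C)C(C)C)CCC[C@@]34C
F9 | step 8 | methyl (2E)-5-[(1S,5S,8aS)-5,8a-dimethyl-2-oxo-5-{[tri(propan-2-yl)silyl]oxymethyl}-1,2,3,5,6,7,8,8a-octahydronaphthalen-1-yl]-3-methylpent-2-enoate | COC(=O)/C=C(\C)CC[C@@H]1C(=O)CC=C2[C@@](C)(CO[Si](C(C)C)(C(C)C)C(C)C)CCC[C@@]12C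
F10 | step 8 | conjugated 6-en-8-one isomer of F9 (labdane numbering, H5 trans to the C10 methyl) | COC(=O)/C=C(\C)CC[C@@H]1C(=O)C=C[C@@H]2[C@@](C)(CO[Si](C(C)C)(C(C)C)C(C)C)CCC[C@@]12C
F11 | step 8 | tertiary allylic alcohol from F10 (8-methyl, 8-hydroxy cis to the C10 methyl, 6-ene) | COC(=O)/C=C(\C)CC[C@@H]1[C@](C)(O)C=C[C@@H]2[C@@](C)(CO[Si](C(C)C)(C(C)C)C(C)C)CCC[C@@]12C
F12 | step 8 | 8-methyl-7-en-6-one (6-oxo analogue of 18) | COC(=O)/C=C(\C)CC[C@@H]1C(C)=CC(=O)[C@@H]2[C@@](C)(CO[Si](C(C)C)(C(C)C)C(C)C)CCC[C@@]12C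
F13 | step 8 | 6-epimer of 18 (axial 6-OH, cis to the C10 methyl) | COC(=O)/C=C(\C)CC[C@@H]1C(C)=C[C@H](O)[C@@H]2[C@@](C)(CO[Si](C(C)C)(C(C)C)C(C)C)CCC[C@@]12C
F14 | step 8 | 4-nitrobenzoate of 18 at the 6-hydroxyl | COC(=O)/C=C(\C)CC[C@@H]1C(C)=C[C@@H](OC(=O)c3ccc(cc3)[N+](=O)[O-])[C@@H]2[C@@](C)(CO[Si](C(C)C)(C(C)C)C(C)C)CCC[C@@]12C
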